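Target stands at 56% with 0.28 mol% free catalyst in the theta run and at 66% with 0.44 mol% in the epsilon run, while 44% and 35% of the starting material remain.

| flask | starting material | reagent | free catalyst | remark |
|---|---|---|---|---|
| theta | 39 mM | 1.1 equiv | 0.28 mol% | run made earlier |
| epsilon | 39 mM | 1.1 equiv | 0.44 mol% | run made earlier |
| delta | 58 mM | 1.1 equiv | 0.2 mol% | run made earlier |
| flask | 39 mM | 1.10 equiv | 0.2 mol% |  |

| run | time / d | target / % | starting material / % |
|---|---|---|---|
| theta | 1.04 | 55 | 42 |
| theta | 2.08 | 56 | 43 |
| theta | 3.00 | 56 | 43 |
| theta | 4.00 | 56 | 44 |
| theta | 5.00 | 55 | 43 |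
| epsilon | 0.417 | 63 | 37 |
| epsilon | 0.833 | 66 | 35 |
| epsilon | 1.25 | 66 | 35 |
| epsilon | 2.50 | 66 | 35 |
| epsilon | 5.00 | 63 | 34 |
| delta | 0.417 | 40 | 60 |
| delta | 1.25 | 43 | 56 |
| delta | 2.50 | 43 | 54 |
| delta | 4.00 | 44 | 55 |
| delta | 5.00 | 45 | 55 |

(standard deviation of a reading: 1.5 percentage points)

1. factor on the rate of making target when 10% of the starting material are converted if free catalyst is charged twice over
2. factor on the rate when 10% of the starting material are converted if free catalyst is charged at 2 mol% instead



My own reckoning supposes that reagent leaves by two paths: into target at a rate proportional to [free catalyst][reagent], and otherwise, two at a time, at a rate proportional to [reagent]². Target made over reagent lost otherwise then equals s/[reagent], where s, in equivalents, is the [reagent] at which both paths run equally, and s goes with [free catalyst], taken as charged. Integrating this ratio from the charge gives reagent left = (s + charge)·exp(−target/s) − s, and target = s·ln(1 + charge/s) once reagent is used up. Solving the plateau for s and dividing by the loading gives the split number. It reads 164 for theta and 158 for epsilon, with a mean of 161.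

For the flask, s is then 0.322 equivalents. At 10% conversion, this reckoning leaves 0.720 equivalents of reagent, against 0.849 with the loading doubled and 0.968 at 2 mol%. Taking [free catalyst] as charged, the factors are 2.36 and 13.4.

The forecast, holding that “this is catalyst death, not equilibrium”, gives 2.15 and 11.3, both below mine.

The simulation gives 2.22 and 12.1.

    catalyst intermediate B → free catalyst + target (k = 1.30 /min)
    starting material + catalyst intermediate A → catalyst intermediate B (k = 2600 /M/min)
    2 reagent → self-condensation product (k = 0.0680 /M/min)
    reagent + free catalyst ⇌ catalyst intermediate A (K = 17.0 /M, k = 36.0 /M/min)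

At 5.00 d the flask holds 0% of its reagent, the limiting reagent, with 51.5% of the starting material left, 100% of the catalyst free and 12.0 mM self-condensation product. The split number 161 puts the flask's target at 47.8% of the starting material charged, and the flask holds 48.5%. The delta run, at the flask's loading but with 58 mM starting material, read 45% at 5.00 d, and the split number gives it 47.8%.

The earlier runs and the new flask were generated by integration with constants of no real substance; the scatter is artificial.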